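Jaspic acid is cut through ring B at C5–C6 and C9–C10. The quaternary C10, which carries the angular methyl and is shared by ring A (C1–C5, C10) and ring B (C5–C10), sits between the C5 methine and C9 with its benzylic C11: the footprint of a diene adding to the methyl-substituted double bond of a toluquinone that lives on as ring A. A titanium–BINOL-catalysed Diels–Alder reaction between 2-methoxy-5-methyl-1,4-benzoquinone and an aryl-bearing (Z)-2-silyloxydiene closes ring B, makes both bonds, fixes C10 absolutely and leaves oxygen at C1, C3, C4 and C8 as handles for every later change.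

Key step: step 3

Assumption: one enantiomer of the BINOL ligand is taken to give the C10 configuration of the target; a calibration run settles the choice.

Conventions: ring carbons are numbered as in the target decalin (C1–C10; C11 is the benzylic carbon). β is the face of the C10 methyl. ArCH2 = 2-methoxy-5-(methoxycarbonyl)benzyl; R = 4-methylpent-3-en-1-yl; TIPS = triisopropylsilyl.

Step 1
Reactants: 1 methyl 3-iodo-4-methoxybenzoate; 2 penta-1,4-dien-3-ol
Product: 3 methyl 4-methoxy-3-(3-oxopent-4-en-1-yl)benzoate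
Conditions: Pd(OAc)2 (5 mol %), Bu4NCl, NaHCO3, DMF, 45 °C, threefold excess of 2
Reagents that add atoms: none
Why: Jeffery-type Heck arylation of a secondary allylic alcohol, in which the aryl–palladium species adds to one vinyl terminus and β-hydride elimination toward the carbinol carbon gives an enol that tautomerises to the β-aryl vinyl ketone, the excess dienol limiting a second arylation; no stereocentre is formed.

Step 2
Reactants: 3 methyl 4-methoxy-3-(3-oxopent-4-en-1-yl)benzoate
Product: 4 methyl 4-methoxy-3-[(2Z)-3-(triisopropylsilyloxy)penta-2,4-dien-1-yl]benzoate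
Conditions: TIPSOTf, Et3N, CH2Cl2, 0 °C to rt
Reagents that add atoms: triisopropylsilyl trifluoromethanesulfonate, CC(C)[Si](C(C)C)(C(C)C)OS(=O)(=O)C(F)(F)F
Why: Soft enolisation with a silyl triflate and an amine can only involve the single α-methylene of the vinyl ketone and should give the favoured Z silyl enol ether, in which the arylmethyl group is trans to the vinyl group as an s-cis reactive diene requires.

Step 3
Reactants: 4 methyl 4-methoxy-3-[(2Z)-3-(triisopropylsilyloxy)penta-2,4-dien-1-yl]benzoate; 5 2-methoxy-5-methyl-1,4-benzoquinone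
Product: 6 cis-fused endo adduct carrying the C8 silyl enol ether
Conditions: TiCl2(BINOLate) (20 mol %; from TiCl2(OiPr)2 and the BINOL enantiomer chosen for the drawn configuration of 6, 4 Å molecular sieves), CH2Cl2, −40 to −20 °C, slight excess of 4
Reagents that add atoms: none
Why: The reaction is a concerted, asynchronous endo [4+2] cycloaddition in which tetravalent titanium binds the C4 carbonyl oxygen and the neighbouring C3 methoxy oxygen of the quinone as a five-membered chelate, so that C10, β to the activated carbonyl, becomes the most electrophilic carbon and pairs with the nucleophilic enol ether carbon of the diene (future C9). The closest known reaction type is the Diels–Alder reaction of quinones under chiral titanium–BINOL Lewis acid catalysis, combined with the known chelation-controlled addition of dienes to the methyl-bearing olefin of this quinone. Ring B is closed as a cyclohexene by intermolecular [4+2] cycloaddition, C9–C10 and C5–C6 forming in the same event across the C5=C10 olefin. C10 is controlled by the BINOL ligand, which screens one face of the chelated quinone; C5 follows from suprafacial addition (H cis to the C10 methyl); C9 follows from the Z enol ether geometry and the endo transition state (C11 trans to the C10 methyl, to be inverted in step 12). The step needs site selectivity, secured by the methoxy group that deactivates the other quinone olefin, and regioselectivity, secured by the chelate together with the polarity of the 2-silyloxydiene, while the bulky triisopropylsilyl group resists silyl transfer to the Lewis acid.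

Step 4
Reactants: 6 cis-fused endo adduct carrying the C8 silyl enol ether
Product: 8 C4 enol triflate of the adduct, via potassium enolate 7 (not isolated)
Conditions: KN(SiMe3)2, THF, −78 °C; then PhNTf2, −78 to 0 °C
Reagents that add atoms: N-phenylbis(trifluoromethanesulfonimide), O=S(=O)(N(c1ccccc1)S(=O)(=O)C(F)(F)F)C(F)(F)F
Why: Enol triflate formation at the only enolisable position (C5–H next to the C4 ketone, since C1 has no α-hydrogen) gives the C4=C5 triflate, which deliberately erases C5 and leaves C9 and C10 untouched.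

Step 5
Reactants: 8 C4 enol triflate of the adduct; 9 5-bromo-2-methylpent-2-ene
Product: 11 3-methoxy-4-R-2,4,7-trien-1-one, via homoprenylzinc bromide 10 (not isolated)
Conditions: 9, Zn dust, LiCl, THF, 50 °C; then 8, PdCl2(dppf) (5 mol %), THF, 50 °C
Reagents that add atoms: none
Why: Negishi sp2–sp3 cross-coupling, in which the alkylzinc bromide tolerates the ketone, the ester and the silyl enol ether and the wide-bite-angle dppf ligand favours reductive elimination over β-hydride elimination; the ring olefin is placed at C4=C5 without ambiguity and no stereocentre is formed.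

Step 6
Reactants: 11 3-methoxy-4-R-2,4,7-trien-1-one
Product: 13 4-R-1,4,7-trien-3-one, via C1 allylic alcohol 12 (not isolated)
Conditions: NaBH4, CeCl3·7H2O, MeOH/THF, 0 °C; then aqueous oxalic acid, THF, 0 °C
Reagents that add atoms: water, O
Why: Stork–Danheiser transposition, in which Luche 1,2-reduction of the vinylogous-ester carbonyl at C1 (the benzoate is inert to NaBH4) gives an allylic alcohol whose mild acid hydrolysis expels the C1 hydroxyl and methanol, so that the carbonyl moves to C3 and the C1 oxygen is removed while the hindered TIPS enol ether should survive the brief dilute acid.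

Step 7
Reactants: 13 4-R-1,4,7-trien-3-one
Product: 14 4-R-4,7-dien-3-one
Conditions: H2 (1 atm), RhCl(PPh3)3 (10 mol %), benzene/EtOH, rt
Reagents that add atoms: none
Why: Homogeneous hydrogenation with RhCl(PPh3)3 is selective for the disubstituted C1=C2 bond of a cross-conjugated 1,4-dien-3-one, as is well known for steroidal dienones, and leaves the tetrasubstituted C4=C5 bond and the trisubstituted side-chain and enol ether olefins.

Step 8
Reactants: 14 4-R-4,7-dien-3-one
Product: 16 4α-methyl-4β-R-5,7-dien-3-one, via potassium dienolate 15 (not isolated)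
Conditions: KOtBu (1.1 equiv), THF/tBuOH, 0 °C; then MeI
Reagents that add atoms: iodomethane, CI
Why: Deconjugative α-alkylation of a 4-substituted Δ4-3-ketone, in which tert-butoxide removes the doubly allylic C6 proton and the extended dienolate is methylated at C4 on the α face, opposite the axial C10 methyl, which sets the quaternary C4 (methyl α, side chain β) and moves the olefin to C5=C6.

Step 9
Reactants: 16 4α-methyl-4β-R-5,7-dien-3-one
Product: 18 C3 enol triflate (Δ2), via potassium enolate 17 (not isolated)
Conditions: KN(SiMe3)2, THF, −78 °C; then PhNTf2, −78 to 0 °C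
Reagents that add atoms: N-phenylbis(trifluoromethanesulfonimide), O=S(=O)(N(c1ccccc1)S(=O)(=O)C(F)(F)F)C(F)(F)F
Why: Enol triflate formation toward C2, the only α-position that still bears hydrogen, as practised on 4,4-disubstituted 3-ketones of triterpenoids; no stereocentre changes.

Step 10
Reactants: 18 C3 enol triflate (Δ2)
Product: 19 4α,10β-dimethyl-4β-R-2,5,7-triene TIPS dienol ether
Conditions: Pd(OAc)2 (5 mol %), PPh3 (10 mol %), HCO2H, Bu3N, DMF, 60 °C
Reagents that add atoms: none
Why: Palladium-catalysed formate reduction of an enol triflate (Cacchi reduction) replaces C–OTf by C–H through a palladium hydride, a non-radical path that cannot cyclise onto the side-chain olefin, and so removes the C3 oxygen.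

Step 11
Reactants: 19 4α,10β-dimethyl-4β-R-2,5,7-triene TIPS dienol ether
Product: 21 5α-H Δ2,6-dien-8-one as C9 epimers, via Δ2,5-dien-8-one 20 (not isolated)
Conditions: Bu4NF, AcOH, THF, 0 °C; then DBU, THF, 40 °C
Reagents that add atoms: none
Why: Fluoride cleaves the silyl dienol ether to the β,γ-enone and base-mediated conjugation through the dienolate then protonates C5 on the α face, away from the axial C10 methyl and the axial C4 side chain, to give the trans ring fusion that is also the expected thermodynamic preference, while C9 epimerises under the same conditions and is left unassigned.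

Step 12
Reactants: 21 5α-H Δ2,6-dien-8-one as C9 epimers
Product: 23 trans-fused 9β-ArCH2 8-ketone, via C9-epimeric 8-ketone 22 (not isolated)
Conditions: H2 (1 atm), RhCl(PPh3)3 (10 mol %), benzene, rt; then NaOMe, MeOH, rt
Reagents that add atoms: none
Why: RhCl(PPh3)3 hydrogenates the two cis-disubstituted olefins (C2=C3 and the enone C6=C7) much faster than the trisubstituted side-chain olefin, and methoxide then equilibrates C9 through the C8 enolate toward the equatorial arylmethyl group (9β, cis to the C10 methyl), the epimer also favoured by axial protonation from the α face, with the minor epimer recyclable under the same conditions.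

Step 13
Reactants: 23 trans-fused 9β-ArCH2 8-ketone
Product: 25 Δ7 enol triflate, via potassium enolate 24 (not isolated)
Conditions: KN(SiMe3)2, THF, −78 °C; then PhNTf2, −78 to 0 °C
Reagents that add atoms: N-phenylbis(trifluoromethanesulfonimide), O=S(=O)(N(c1ccccc1)S(=O)(=O)C(F)(F)F)C(F)(F)F
Why: Kinetic enol triflate formation, in which the hindered amide base removes a C7 methylene proton and not the C9 methine next to quaternary C10, so the Δ7 triflate forms without touching C9.

Step 14
Reactants: 25 Δ7 enol triflate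
Product: 26 jaspic acid methyl ester methyl ether
Conditions: MeZnCl, Pd(PPh3)4 (5 mol %), THF, 50 °C
Reagents that add atoms: methylzinc chloride, C[Zn]Cl
Why: Negishi methylation of the enol triflate installs the C8 methyl and fixes the C7=C8 olefin, and the organozinc reagent leaves the methyl ester alone.

Step 15
Reactants: 26 jaspic acid methyl ester methyl ether
Product: 28 jaspic acid, via disodium salt 27 (not isolated)
Conditions: NaSEt (excess), DMF, 130 °C; then 1 M HCl
Reagents that add atoms: none
Why: Thiolate SN2 demethylation cleaves both the methyl ester and the aryl methyl ether (activated by the para carboxyl group) without acid, so both trisubstituted olefins are safe, and acidification liberates the phenol acid.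

Compound list

1 | methyl 3-iodo-4-methoxybenzoate | COC(=O)c1ccc(OC)c(I)c1 | starting material
2 | penta-1,4-dien-3-ol | C=CC(O)C=C | starting material
3 | methyl 4-methoxy-3-(3-oxopent-4-en-1-yl)benzoate | C=CC(=O)CCc1cc(C(=O)OC)ccc1OC | intermediate
4 | methyl 4-methoxy-3-[(2Z)-3-(triisopropylsilyloxy)penta-2,4-dien-1-yl]benzoate | C=C/C(O[Si](C(C)C)(C(C)C)C(C)C)=C/Cc1cc(C(=O)OC)ccc1OC | intermediate
5 | 2-methoxy-5-methyl-1,4-benzoquinone | COC1=CC(=O)C(C)=CC1=O | starting material
6 | cis-fused endo adduct: 3-methoxy-10β-methyl-9α-ArCH2-8-TIPSO-decalin-2,7-diene-1,4-dione, 5β-H | COC1=CC(=O)[C@]2(C)[C@H](Cc3cc(C(=O)OC)ccc3OC)C(O[Si](C(C)C)(C(C)C)C(C)C)=CC[C@@H]2C1=O | intermediate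
7 | potassium C4(O)=C5 enolate of 6 | COC1=CC(=O)[C@]2(C)[C@H](Cc3cc(C(=O)OC)ccc3OC)C(O[Si](C(C)C)(C(C)C)C(C)C)=CCC2=C1[O-].[K+] | intermediate (not isolated)
8 | C4 enol triflate: 3-methoxy-4-triflyloxy-10β-methyl-9α-ArCH2-8-TIPSO-decalin-2,4,7-trien-1-one | COC1=CC(=O)[C@]2(C)[C@H](Cc3cc(C(=O)OC)ccc3OC)C(O[Si](C(C)C)(C(C)C)C(C)C)=CCC2=C1OS(=O)(=O)C(F)(F)F | intermediate
9 | 5-bromo-2-methylpent-2-ene | CC(C)=CCCBr | starting material
10 | (4-methylpent-3-en-1-yl)zinc bromide | CC(C)=CCC[Zn]Br | intermediate (not isolated)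
11 | 3-methoxy-4-R-10β-methyl-9α-ArCH2-8-TIPSO-decalin-2,4,7-trien-1-one | COC1=CC(=O)[C@]2(C)[C@H](Cc3cc(C(=O)OC)ccc3OC)C(O[Si](C(C)C)(C(C)C)C(C)C)=CCC2=C1CCC=C(C)C | intermediate
12 | C1 alcohol of 11 (both C1 epimers) | COC1=CC(O)[C@]2(C)[C@H](Cc3cc(C(=O)OC)ccc3OC)C(O[Si](C(C)C)(C(C)C)C(C)C)=CCC2=C1CCC=C(C)C | intermediate (not isolated)
13 | 4-R-10β-methyl-9α-ArCH2-8-TIPSO-decalin-1,4,7-trien-3-one | CC(C)=CCCC1=C2CC=C(O[Si](C(C)C)(C(C)C)C(C)C)[C@@H](Cc3cc(C(=O)OC)ccc3OC)[C@@]2(C)C=CC1=O | intermediate
14 | 4-R-10β-methyl-9α-ArCH2-8-TIPSO-decalin-4,7-dien-3-one | CC(C)=CCCC1=C2CC=C(O[Si](C(C)C)(C(C)C)C(C)C)[C@@H](Cc3cc(C(=O)OC)ccc3OC)[C@@]2(C)CCC1=O | intermediate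
15 | potassium 3,5-dienolate of 14 | CC(C)=CCCC1=C([O-])CC[C@]2(C)[C@H](Cc3cc(C(=O)OC)ccc3OC)C(O[Si](C(C)C)(C(C)C)C(C)C)=CC=C12.[K+] | intermediate (not isolated)
16 | 4α,10β-dimethyl-4β-R-9α-ArCH2-8-TIPSO-decalin-5,7-dien-3-one | CC(C)=CCC[C@@]1(C)C(=O)CC[C@]2(C)[C@H](Cc3cc(C(=O)OC)ccc3OC)C(O[Si](C(C)C)(C(C)C)C(C)C)=CC=C12 | intermediate
17 | potassium C2=C3 enolate of 16 | CC(C)=CCC[C@@]1(C)C([O-])=CC[C@]2(C)[C@H](Cc3cc(C(=O)OC)ccc3OC)C(O[Si](C(C)C)(C(C)C)C(C)C)=CC=C12.[K+] | intermediate (not isolated)
18 | 3-triflyloxy-4α,10β-dimethyl-4β-R-9α-ArCH2-8-TIPSO-decalin-2,5,7-triene | CC(C)=CCC[C@@]1(C)C(OS(=O)(=O)C(F)(F)F)=CC[C@]2(C)[C@H](Cc3cc(C(=O)OC)ccc3OC)C(O[Si](C(C)C)(C(C)C)C(C)C)=CC=C12 | intermediate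
19 | 4α,10β-dimethyl-4β-R-9α-ArCH2-8-TIPSO-decalin-2,5,7-triene | CC(C)=CCC[C@@]1(C)C=CC[C@]2(C)[C@H](Cc3cc(C(=O)OC)ccc3OC)C(O[Si](C(C)C)(C(C)C)C(C)C)=CC=C12 | intermediate
20 | 4α,10β-dimethyl-4β-R-9α-ArCH2-decalin-2,5-dien-8-one | CC(C)=CCC[C@@]1(C)C=CC[C@]2(C)[C@H](Cc3cc(C(=O)OC)ccc3OC)C(=O)CC=C12 | intermediate (not isolated)
21 | 4α,10β-dimethyl-4β-R-9-ArCH2-decalin-2,6-dien-8-one, 5α-H, both C9 epimers | CC(C)=CCC[C@@]1(C)C=CC[C@]2(C)C(Cc3cc(C(=O)OC)ccc3OC)C(=O)C=C[C@@H]12 | intermediate
22 | 4α,10β-dimethyl-4β-R-9-ArCH2-decalin-8-one, 5α-H, both C9 epimers | CC(C)=CCC[C@@]1(C)CCC[C@]2(C)C(Cc3cc(C(=O)OC)ccc3OC)C(=O)CC[C@@H]12 | intermediate (not isolated)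
23 | 4α,10β-dimethyl-4β-R-9β-ArCH2-decalin-8-one, 5α-H (trans-fused) | CC(C)=CCC[C@@]1(C)CCC[C@]2(C)[C@@H](Cc3cc(C(=O)OC)ccc3OC)C(=O)CC[C@@H]12 | intermediate
24 | potassium C7=C8 enolate of 23 | CC(C)=CCC[C@@]1(C)CCC[C@]2(C)[C@@H](Cc3cc(C(=O)OC)ccc3OC)C([O-])=CC[C@@H]12.[K+] | intermediate (not isolated)
25 | 8-triflyloxy-4α,10β-dimethyl-4β-R-9β-ArCH2-decal-7-ene, 5α-H | CC(C)=CCC[C@@]1(C)CCC[C@]2(C)[C@@H](Cc3cc(C(=O)OC)ccc3OC)C(OS(=O)(=O)C(F)(F)F)=CC[C@@H]12 | intermediate
26 | jaspic acid methyl ester methyl ether (4α,8,10β-trimethyl-4β-R-9β-ArCH2-decal-7-ene, 5α-H) | CC(C)=CCC[C@@]1(C)CCC[C@]2(C)[C@@H](Cc3cc(C(=O)OC)ccc3OC)C(C)=CC[C@@H]12 | intermediate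
27 | disodium phenolate carboxylate of jaspic acid | CC(C)=CCC[C@@]1(C)CCC[C@]2(C)[C@@H](Cc3cc(C(=O)[O-])ccc3[O-])C(C)=CC[C@@H]12.[Na+].[Na+] | intermediate (not isolated)
28 | jaspic acid | CC(C)=CCC[C@@]1(C)CCC[C@]2(C)[C@@H](Cc3cc(C(=O)O)ccc3O)C(C)=CC[C@@H]12 | target

Total step count: 15. Longest linear sequence: 15 steps (1 to 28; 2, 5 and 9 are purchased).

Steps most likely to fail

Step 3. The titanium complex may discriminate poorly between the two faces of this hindered, trisubstituted dienophile, or the Lewis acid may strip the silyl group from the diene before cycloaddition. Fallback: setting out from 4 and 5, the cycloaddition is run without a chiral ligand, either with the achiral chelating Lewis acid TiCl2(OiPr)2 (CH2Cl2, −40 °C) or thermally in toluene. This should give the racemic cis-fused endo adduct F1, and absolute configuration then comes from resolution by preparative chromatography on a chiral stationary phase. The route is rejoined at 6.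

Step 11. Migration of the olefin into conjugation may stay incomplete, or protonation at C5 may show poor facial selectivity and give cis-fused material. Fallback: setting out from 19, the C5 hydrogen is delivered by a catalyst instead of a proton source. Cr(CO)3(η6-naphthalene) with H2 (5 MPa, acetone, 40 °C) adds hydrogen 1,4 across the cisoid C5=C6–C7=C8 diene from the open α face and ignores isolated olefins, giving the 5α,8α-dihydro allylic silyl ether F2. Bu4NF in THF then gives the allylic alcohol F3, and oxidation with MnO2 in CH2Cl2 gives the Δ6-8-ketone as its 9α epimer. That is one of the epimers that make up 21, where the route is rejoined.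

Step 12. The methoxide equilibrium at C9 may be flat and leave much of the axial 9α epimer. Fallback: setting out from 21, C9 is set under kinetic instead of thermodynamic control. KN(SiMe3)2 (THF, −78 °C) removes the C9 proton of both epimers and gives one cross-conjugated potassium dienolate F4. A quench at −78 °C with the hindered proton donor 2,6-di-tert-butyl-4-methylphenol should protonate C9 from the α face, opposite the C10 methyl, to give the 9β-ArCH2 Δ2,6-dien-8-one F5. Hydrogenation with RhCl(PPh3)3 and H2 in benzene, without base, then gives 23, where the route is rejoined.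

Further compounds
F1 | step 3 | racemic cis-fused endo adduct (6 and its enantiomer, 1:1) | COC1=CC(=O)[C@]2(C)[C@H](Cc3cc(C(=O)OC)ccc3OC)C(O[Si](C(C)C)(C(C)C)C(C)C)=CC[C@@H]2C1=O.COC1=CC(=O)[C@@]2(C)[C@@H](Cc3cc(C(=O)OC)ccc3OC)C(O[Si](C(C)C)(C(C)C)C(C)C)=CC[C@H]2C1=O
F2 | step 11 | 8β-TIPSO-4α,10β-dimethyl-4β-R-9α-ArCH2-decalin-2,6-diene, 5α-H, 8α-H | CC(C)=CCC[C@@]1(C)C=CC[C@]2(C)[C@H](Cc3cc(C(=O)OC)ccc3OC)[C@@H](O[Si](C(C)C)(C(C)C)C(C)C)C=C[C@@H]12
F3 | step 11 | 4α,10β-dimethyl-4β-R-9α-ArCH2-decalin-2,6-dien-8β-ol, 5α-H | CC(C)=CCC[C@@]1(C)C=CC[C@]2(C)[C@H](Cc3cc(C(=O)OC)ccc3OC)[C@@H](O)C=C[C@@H]12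
F4 | step 12 | potassium C8(O)=C9 cross-conjugated dienolate of 21 | CC(C)=CCC[C@@]1(C)C=CC[C@]2(C)C(Cc3cc(C(=O)OC)ccc3OC)=C([O-])C=C[C@@H]12.[K+]
F5 | step 12 | 4α,10β-dimethyl-4β-R-9β-ArCH2-decalin-2,6-dien-8-one, 5α-H | CC(C)=CCC[C@@]1(C)C=CC[C@]2(C)[C@@H](Cc3cc(C(=O)OC)ccc3OC)C(=O)C=C[C@@H]12
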